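Free catalyst plus spent catalyst always adds up to the charge, so spent catalyst counts how far the flask has run.

    gas phase ⇌ dissolved gas, rate k1*(csat - [dissolved gas]) (k1 = 1.3 /min, csat = 63 mM)
    substrate + dissolved gas + free catalyst → free catalyst + target (k2 = 720 /M²/min)
    substrate + free catalyst → spent catalyst (k3 = 0.45 /M/min)
    target + free catalyst ⇌ isomer of the product + free catalyst, rate k4*[free catalyst]*[target] forward; the back reaction follows from the equilibrium constant (K4 = 18, k4 = 17 /M/min)

substrate 0.50 M; gas phase 63 mM (held); free catalyst 5.0 mM; time 2.0 h

- at the start none of the gas is dissolved
- run time (flask): 2.0 h

1. how much target there is at 2.0 h, in percent of the substrate charged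
2. the change that raises the amount of target at 2.0 h, in percent of the substrate charged most ("none" if none brings more than 2 percentage points) (larch / oak / alder / none)
3. amount of target at 2.0 h, in percent of the substrate charged, after oak

1. Free catalyst is lost to substrate in a pseudo-first-order way, with a lifetime of 4.44 min at the charge. That is far shorter than the run, so I reckon per catalyst lost, not per minute.

2. Substrate and free catalyst act on both the making step and the loss step. Their ratio therefore depends on the gas. At saturation, the capacity is the substrate that the charged catalyst can convert before it is spent, as a fraction of the substrate charged: 1.01.

3. That end says full conversion, but one number is not enough. No gas is dissolved at the start, and demand against transfer is 1.38. Early on, gas stands near 41.9% of saturation. Averaging this end with saturation gives conversion 71.5%.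

4. Isomerisation against catalyst loss is 0.378. Taken at mid-run, it gives isomer 21.0%. So target is 50.5%.

5. Doubling transfer gives 54.9%. Larch and oak double capacity to 2.02. Isomerisation has a forward half-life of 0.14 h at the charged catalyst, shorter than the run. But that half-life is reckoned at the charge and free catalyst is being lost, so it does not show that equilibrium is reached. I therefore score both at the equilibrium floor 5.26%, as a low mark for target and not as an estimate of it. On these rough scores my choice is alder, and for oak I commit only to a target above 5.26%.

6. The forecast gives 49%, alder and 13% after oak, holding that “faster gas transfer gives a modest gain”.

7. The flask gives 49.0%, alder (gain 4.9 percentage points) and 19.5% after oak. Substrate left is 36%, so the flask used 63.6% of its capacity. Its conversion, 64.0%, and its isomer, 14.1%, both fall below my figures, so my target came close through offsetting errors.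

8. In the neighbour flask with 0.12 M of substrate, capacity is 4.20, so catalyst should outlast substrate. That flask ends with substrate 0%, free catalyst 69.8%, target 5.28% and isomer 93.5%.

The numbers of this flask were drawn at random within sensible limits; the result is computed.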